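**Plan**
- **Cuts:** in each of the three guaiacylglycerol units, the Cα–Cβ bond and the Cβ–O(aryl) bond are cut, the outer unit first and then both inner units at once. Last come the C8–C8' bond and the two C7–O bonds of the furofuran core.
- **Enabling feature:** the two inner units are bound through their Cβ–O bonds to C4 of the two syringyl rings of the 3,7-dioxabicyclo[3.3.0]octane core. Both are erythro (αS,βR), so the core plus these two arms has a C2 axis and one chiral promoter can build both arms in a single operation.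
- **Forward order:** both tetrahydrofuran rings form together when sinapyl alcohol is dimerised, and no further ring is made. The chain then grows outwards by O-alkylation with BrCH2C(O)SEt, twofold aldol, reduction, silylation, release of one phenol, O-alkylation, third aldol, reduction and desilylation.
- **Stereochemistry:** the core takes its relative configuration from the dimerisation and its absolute configuration (7R,8S,7'R,8'S) from resolution. The four inner centres come from the anti-selective Mukaiyama aldol with Sn(OTf)2 and the (R)-diamine, and the two outer centres (αR,βS) from the same reaction with the (S)-diamine.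

Key step: step 6

Assumption 1: the sense of induction of the α-benzyloxy donor with benzaldehyde ((S)-diamine gives the (2R,3R)-anti adduct) is taken to hold for α-aryloxy donors, so the (R)-diamine serves the inner arms and the (S)-diamine the outer one.
Assumption 2: LDA/TMSCl is taken to give the same olefin geometry as with S-ethyl benzyloxythioacetate, namely Z by CIP ranking (aryloxy cis to SEt).
Remark: both enantiomers of 1-ethyl-2-(piperidin-1-ylmethyl)pyrrolidine are treated as available ligands (three routine steps from D- or L-proline, recovered by acid extraction) and are not counted.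

**Step 1**
Reactants: 1 sinapyl alcohol (two molecules)
Product: 2 (±)-syringaresinol (racemic cis-fused 2,6-diaryl-3,7-dioxabicyclo[3.3.0]octane, both 4-hydroxy-3,5-dimethoxyphenyl groups on the convex face)
Conditions: FeCl3·6H2O (1.1 equiv per phenol), acetone–H2O, rt
Reagents that add atoms: none
Why: Oxidative phenol coupling, in which two sinapyl radicals join at C8–C8' because both ortho positions carry methoxy groups, and each quinone methide is then captured by the γ-hydroxyl of the other half in a 5-exo addition, which gives the cis-fused bicycle with both aryl groups exo as the racemate.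

**Step 2**
Reactants: 2 (±)-syringaresinol
Product: 3 (−)-syringaresinol, (7R,8S,7'R,8'S), that is 4,4'-[(1R,3aS,4R,6aS)-tetrahydro-1H,3H-furo[3,4-c]furan-1,4-diyl]bis(2,6-dimethoxyphenol)
Conditions: preparative HPLC, cellulose tris(3,5-dimethylphenylcarbamate) on silica, hexane–EtOH, rt; levorotatory fraction kept
Reagents that add atoms: none
Why: Enantiomer separation by chromatography on a polysaccharide chiral stationary phase, a resolution type established for furofuran lignans, changes no bond and fixes the absolute configuration of all four core centres by keeping the levorotatory enantiomer.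

**Step 3**
Reactants: 4 bromoacetyl bromide; 5 ethanethiol
Product: 6 S-ethyl bromothioacetate
Conditions: pyridine (1.0 equiv), CH2Cl2, −20 → 0 °C
Reagents that add atoms: none
Why: Acyl substitution (thioester formation), in which the acyl bromide is far more electrophilic than the primary alkyl bromide, so one equivalent of thiol at low temperature exchanges only the C(O)–Br bond.

**Step 4**
Reactants: 3 (−)-syringaresinol; 6 S-ethyl bromothioacetate (two molecules)
Product: 7 (−)-syringaresinol 4,4'-bis(O-CH2C(O)SEt) ether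
Conditions: K2CO3, 6 (2.4 equiv), dry DMF, rt → 40 °C
Reagents that add atoms: none
Why: Twofold Williamson ether synthesis, in which the α-bromo thioester is an activated SN2 electrophile that even the flanked syringyl phenoxides attack at carbon, while the core stereocentres are inert to carbonate.

**Step 5**
Reactants: 8 vanillin
Product: 9 4-(tert-butyldimethylsilyloxy)-3-methoxybenzaldehyde
Conditions: TBSCl, imidazole, DMF, rt
Reagents that add atoms: TBSCl, CC(C)(C)[Si](C)(C)Cl
Why: Standard phenol silylation, with a fluoride-labile group chosen because hydrogenolysis of a benzyl ether would later endanger the benzylic C–O bonds of the furofuran and of the carbinols.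

**Step 6**
Reactants: 7 (−)-syringaresinol 4,4'-bis(O-CH2C(O)SEt) ether; 9 4-(tert-butyldimethylsilyloxy)-3-methoxybenzaldehyde (two molecules)
Product: 11 C2-symmetric bis(erythro α-aryloxy-β-hydroxy thioester) in which each syringyl O-4 is bound to C2 of an S-ethyl (2S,3S)-3-hydroxy-3-[4-(tert-butyldimethylsilyloxy)-3-methoxyphenyl]propanethioate unit, via bis(Z silyl ketene thioacetal) 10 (not isolated)
Conditions: (a) LDA (2.3 equiv), TMSCl (3 equiv), THF, −78 °C; evaporation, toluene–hexane, filtration under Ar; (b) Sn(OTf)2 (2.6 equiv), (R)-1-ethyl-2-(piperidin-1-ylmethyl)pyrrolidine (3.1 equiv), Bu2Sn(OAc)2 (2.8 equiv), 9 (3 equiv), CH2Cl2, −78 °C; sat. aq NaHCO3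
Reagents that add atoms: TMSCl, C[Si](C)(C)Cl (its Me3Si groups stand in 10 only and are lost again on the way to 11)
Why: LDA and TMSCl turn each OCH2C(O)SEt arm of 7 into a Z silyl ketene thioacetal whose nucleophilic carbon already carries the aryl ether oxygen; aldehyde 9, bound to the diamine-chelated divalent tin centre, is then attacked through an open transition state, the silyl group passes to triflate, and the tin aldolate is hydrolysed on work-up. The closest known reaction type is the anti-selective asymmetric Mukaiyama aldol of Z α-benzyloxy thioester silyl ketene acetals with aromatic aldehydes under Sn(OTf)2, a proline-derived diamine and Bu2Sn(OAc)2. No ring closes, and the step forms the Cα–Cβ bond of each inner arm, two C–C bonds in all. The configuration at each carbinol carbon Cα follows from the aldehyde face left open by the (R)-diamine, and that at each Cβ follows from the Z geometry together with contact of the donor ether oxygen (or a flanking methoxy oxygen) with tin, which places aryloxy and hydroxyl anti (erythro) and gives (2S,3S) in both arms. The step needs the same sense of induction twice and no interference from the core, which is secured because the C2 axis makes the two arms homotopic, each reacting carbon is separated from the nearest core stereocentre by a whole syringyl ring, and 7 offers no other acidic or electrophilic site. Because the core is a single enantiomer, a stereochemical slip in one arm gives a diastereomer that chromatography can remove, not an enantiomer.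

**Step 7**
Reactants: 11 C2-symmetric bis(erythro α-aryloxy-β-hydroxy thioester)
Product: 12 C2-symmetric tetraol, both arms (αS,βR)-erythro 1-aryl-2-aryloxypropane-1,3-diols with the terminal phenols as TBS ethers
Conditions: LiBH4 (6 equiv), THF, 0 °C → rt
Reagents that add atoms: none
Why: Thioester-to-alcohol hydride reduction, in which LiBH4 converts both C(O)SEt groups into CH2OH without touching silyl ethers or the furofuran, no stereocentre takes part, and the low temperature keeps the β-alkoxide from retro-aldol cleavage.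

**Step 8**
Reactants: 12 C2-symmetric tetraol
Product: 13 C2-symmetric hexakis(TBS) ether (four alkyl and two aryl silyl ethers)
Conditions: TBSOTf (6 equiv), 2,6-lutidine, CH2Cl2, −78 → 0 °C
Reagents that add atoms: TBSOTf, CC(C)(C)[Si](C)(C)OS(=O)(=O)C(F)(F)F
Why: Exhaustive O-silylation with a silyl triflate under basic buffering, preferred to acetonides because an erythro 1,3-diol would have to form a 4,5-disubstituted dioxane under acid that can ionise these electron-rich benzylic carbinols, and because all silyl groups can leave together at the end.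

**Step 9**
Reactants: 13 C2-symmetric hexakis(TBS) ether
Product: 14 monophenol (one terminal guaiacyl OH free, five TBS ethers kept)
Conditions: TBAF–AcOH (1:1, 0.8 equiv), THF, −20 → 0 °C; recovered 13 resubmitted
Reagents that add atoms: none
Why: Fluoride-induced desilylation with the reagent as the limiting component, in which aryl silyl ethers are cleaved much faster than alkyl ones because phenoxide is the better leaving group, and the two aryl silyl ethers are homotopic so that only one monophenol can form.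

**Step 10**
Reactants: 14 monophenol; 6 S-ethyl bromothioacetate
Product: 15 mono(aryloxythioacetate), the freed guaiacyl O-4 carrying CH2C(O)SEt
Conditions: K2CO3, 6 (1.3 equiv), dry acetone, rt
Reagents that add atoms: none
Why: Williamson ether synthesis of an unhindered guaiacyl phenoxide with an activated bromide, fast enough at room temperature in a dry aprotic medium that the remaining aryl silyl ether is not disturbed.

**Step 11**
Reactants: 15 mono(aryloxythioacetate); 9 4-(tert-butyldimethylsilyloxy)-3-methoxybenzaldehyde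
Product: 17 erythro α-aryloxy-β-hydroxy thioester of the outer unit, new S-ethyl (2R,3R)-propanethioate segment, via Z silyl ketene thioacetal 16 (not isolated)
Conditions: (a) LDA (1.2 equiv), TMSCl (1.5 equiv), THF, −78 °C; evaporation, toluene–hexane, filtration under Ar; (b) Sn(OTf)2 (1.4 equiv), (S)-1-ethyl-2-(piperidin-1-ylmethyl)pyrrolidine (1.7 equiv), Bu2Sn(OAc)2 (1.5 equiv), 9 (1.6 equiv), CH2Cl2, −78 °C; sat. aq NaHCO3
Reagents that add atoms: TMSCl, C[Si](C)(C)Cl (its Me3Si group stands in 16 only and is lost again on the way to 17)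
Why: The same anti-selective asymmetric Mukaiyama aldol as in step 6 but with the enantiomeric promoter, so that aldehyde face and anti relationship now give the (2R,3R) thioester (erythro, later αR,βS), while the resident stereocentres lie beyond an aromatic ring and should not compete with reagent control.

**Step 12**
Reactants: 17 erythro α-aryloxy-β-hydroxy thioester of the outer unit
Product: 18 outer (αR,βS)-erythro 1,3-diol, six TBS ethers kept
Conditions: LiBH4 (3 equiv), THF, 0 °C → rt
Reagents that add atoms: none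
Why: Thioester-to-alcohol hydride reduction as in step 7, which leaves all silyl ethers and all ten stereocentres untouched.

**Step 13**
Reactants: 18 outer (αR,βS)-erythro 1,3-diol
Product: 19 target CNP0316493.2
Conditions: TBAF–AcOH (1:1, excess), THF, rt; reversed-phase chromatography
Reagents that add atoms: none
Why: Global fluoride desilylation, in which buffered TBAF cleaves the two aryl and four alkyl silyl ethers under nearly neutral conditions, so that neither acid-induced ionisation at Cα nor quinone methide formation from the freed phenols can scramble the benzylic stereocentres.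

**Compound list**

1 | sinapyl alcohol | COc1cc(/C=C/CO)cc(OC)c1O | starting material
2 | (±)-syringaresinol (racemate, both enantiomers written) | COc1cc(cc(OC)c1O)[C@@H]1OC[C@@H]2[C@H]1CO[C@H]2c1cc(OC)c(O)c(OC)c1.COc1cc(cc(OC)c1O)[C@H]1OC[C@H]2[C@@H]1CO[C@@H]2c1cc(OC)c(O)c(OC)c1 | intermediate
3 | (−)-syringaresinol, (7R,8S,7'R,8'S) | COc1cc(cc(OC)c1O)[C@@H]1OC[C@@H]2[C@H]1CO[C@H]2c1cc(OC)c(O)c(OC)c1 | intermediate
4 | bromoacetyl bromide | BrCC(Br)=O | starting material
5 | ethanethiol | CCS | starting material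
6 | S-ethyl bromothioacetate | CCSC(=O)CBr | intermediate
7 | (−)-syringaresinol 4,4'-bis(O-CH2C(O)SEt) ether | CCSC(=O)COc1c(OC)cc(cc1OC)[C@@H]1OC[C@@H]2[C@H]1CO[C@H]2c1cc(OC)c(OCC(=O)SCC)c(OC)c1 | intermediate
8 | vanillin | COc1cc(C=O)ccc1O | starting material
9 | 4-(tert-butyldimethylsilyloxy)-3-methoxybenzaldehyde | COc1cc(C=O)ccc1O[Si](C)(C)C(C)(C)C | intermediate
10 | (−)-syringaresinol 4,4'-bis[(Z)-2-(ethylsulfanyl)-2-(trimethylsilyloxy)ethenyl] ether | CCS/C(O[Si](C)(C)C)=C\Oc1c(OC)cc(cc1OC)[C@@H]1OC[C@@H]2[C@H]1CO[C@H]2c1cc(OC)c(O/C=C(\SCC)O[Si](C)(C)C)c(OC)c1 | intermediate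
11 | C2-symmetric bis[(2S,3S)-anti aldol thioester], phenols as TBS ethers | COc1cc(ccc1O[Si](C)(C)C(C)(C)C)[C@H](O)[C@@H](C(=O)SCC)Oc1c(OC)cc(cc1OC)[C@@H]1OC[C@@H]2[C@H]1CO[C@H]2c1cc(OC)c(O[C@H](C(=O)SCC)[C@@H](O)c2ccc(O[Si](C)(C)C(C)(C)C)c(OC)c2)c(OC)c1 | intermediate
12 | C2-symmetric (αS,βR),(αS,βR)-tetraol, phenols as TBS ethers | COc1cc(ccc1O[Si](C)(C)C(C)(C)C)[C@H](O)[C@@H](CO)Oc1c(OC)cc(cc1OC)[C@@H]1OC[C@@H]2[C@H]1CO[C@H]2c1cc(OC)c(O[C@H](CO)[C@@H](O)c2ccc(O[Si](C)(C)C(C)(C)C)c(OC)c2)c(OC)c1 | intermediate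
13 | C2-symmetric hexakis(TBS) ether | COc1cc(ccc1O[Si](C)(C)C(C)(C)C)[C@H](O[Si](C)(C)C(C)(C)C)[C@@H](CO[Si](C)(C)C(C)(C)C)Oc1c(OC)cc(cc1OC)[C@@H]1OC[C@@H]2[C@H]1CO[C@H]2c1cc(OC)c(O[C@H](CO[Si](C)(C)C(C)(C)C)[C@@H](O[Si](C)(C)C(C)(C)C)c2ccc(O[Si](C)(C)C(C)(C)C)c(OC)c2)c(OC)c1 | intermediate
14 | monophenol, pentakis(TBS) ether | COc1cc(ccc1O)[C@H](O[Si](C)(C)C(C)(C)C)[C@@H](CO[Si](C)(C)C(C)(C)C)Oc1c(OC)cc(cc1OC)[C@@H]1OC[C@@H]2[C@H]1CO[C@H]2c1cc(OC)c(O[C@H](CO[Si](C)(C)C(C)(C)C)[C@@H](O[Si](C)(C)C(C)(C)C)c2ccc(O[Si](C)(C)C(C)(C)C)c(OC)c2)c(OC)c1 | intermediate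
15 | mono(O-CH2C(O)SEt) ether of 14 | COc1cc(ccc1OCC(=O)SCC)[C@H](O[Si](C)(C)C(C)(C)C)[C@@H](CO[Si](C)(C)C(C)(C)C)Oc1c(OC)cc(cc1OC)[C@@H]1OC[C@@H]2[C@H]1CO[C@H]2c1cc(OC)c(O[C@H](CO[Si](C)(C)C(C)(C)C)[C@@H](O[Si](C)(C)C(C)(C)C)c2ccc(O[Si](C)(C)C(C)(C)C)c(OC)c2)c(OC)c1 | intermediate
16 | (Z)-silyl ketene thioacetal of 15 | COc1cc(ccc1O/C=C(\SCC)O[Si](C)(C)C)[C@H](O[Si](C)(C)C(C)(C)C)[C@@H](CO[Si](C)(C)C(C)(C)C)Oc1c(OC)cc(cc1OC)[C@@H]1OC[C@@H]2[C@H]1CO[C@H]2c1cc(OC)c(O[C@H](CO[Si](C)(C)C(C)(C)C)[C@@H](O[Si](C)(C)C(C)(C)C)c2ccc(O[Si](C)(C)C(C)(C)C)c(OC)c2)c(OC)c1 | intermediate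
17 | outer (2R,3R)-anti aldol thioester, six TBS ethers | COc1cc([C@@H](O)[C@H](C(=O)SCC)Oc2ccc([C@H](O[Si](C)(C)C(C)(C)C)[C@@H](CO[Si](C)(C)C(C)(C)C)Oc3c(OC)cc([C@@H]4OC[C@@H]5[C@H]4CO[C@H]5c4cc(OC)c(O[C@H](CO[Si](C)(C)C(C)(C)C)[C@@H](O[Si](C)(C)C(C)(C)C)c5ccc(O[Si](C)(C)C(C)(C)C)c(OC)c5)c(OC)c4)cc3OC)cc2OC)ccc1O[Si](C)(C)C(C)(C)C | intermediate
18 | outer (αR,βS)-diol, six TBS ethers | COc1cc([C@@H](O)[C@H](CO)Oc2ccc([C@H](O[Si](C)(C)C(C)(C)C)[C@@H](CO[Si](C)(C)C(C)(C)C)Oc3c(OC)cc([C@@H]4OC[C@@H]5[C@H]4CO[C@H]5c4cc(OC)c(O[C@H](CO[Si](C)(C)C(C)(C)C)[C@@H](O[Si](C)(C)C(C)(C)C)c5ccc(O[Si](C)(C)C(C)(C)C)c(OC)c5)c(OC)c4)cc3OC)cc2OC)ccc1O[Si](C)(C)C(C)(C)C | intermediate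
19 | CNP0316493.2 | COc1cc([C@@H](O)[C@H](CO)Oc2ccc([C@H](O)[C@@H](CO)Oc3c(OC)cc([C@@H]4OC[C@@H]5[C@H]4CO[C@H]5c4cc(OC)c(O[C@H](CO)[C@@H](O)c5ccc(O)c(OC)c5)c(OC)c4)cc3OC)cc2OC)ccc1O | target

**Totals**
Total step count: 13.
Longest linear sequence: 11 steps (1, 2, 4, 6, 7, 8, 9, 10, 11, 12, 13) from sinapyl alcohol.

**Steps most likely to fail**

**Step 6.**
- **Risk:** anti selectivity may erode. An aryl ether oxygen flanked by two methoxy groups is a weaker donor towards tin than a benzyl ether oxygen, so the donor may react through the syn-selective arrangement typical of bulky α-silyloxy donors. In a twofold reaction every shortfall counts twice.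
- **Fallback:** this uses auxiliary control in a closed transition state followed by inversion. It sets out from 3 and comes back at 13.
- Lithiated (S)-4-benzyloxazolidin-2-one is acylated with 4 to give (S)-4-benzyl-3-(bromoacetyl)oxazolidin-2-one F1.
- F1 alkylates both phenols of 3 (K2CO3, DMF) to give the bis(N-aryloxyacetyl imide) F2.
- Enolisation with Bu2BOTf/iPr2NEt and addition of 9 is an Evans syn aldol, established for aryloxyacetyl imides. It gives the bis[(2S,3R)-syn aldol imide] F3, which has the correct Cβ and the epimeric Cα.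
- LiBH4 releases the auxiliary and gives the threo,threo-tetraol F4.
- TBSCl/imidazole at 0 °C silylates only the primary hydroxyls to give the bis(primary TBS ether) F5.
- A Mitsunobu reaction (PPh3, DIAD, 4-nitrobenzoic acid) inverts both benzylic carbinols to give the bis(4-nitrobenzoate) F6.
- LiBH4 removes the esters to give the erythro,erythro-diol F7.
- TBSOTf/2,6-lutidine then leads to 13.

**Step 9.**
- **Risk:** over-cleavage at the second phenol and creeping loss of primary alkyl silyl ethers may leave a mixture whose components differ little in polarity.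
- **Fallback:** the differentiation is moved from the deprotection to the bond formation. It sets out from 13 and comes back at 15.
- Excess TBAF–AcOH at 0 °C removes both aryl silyl ethers to give the bisphenol F8.
- F8 is alkylated with a deficiency of 6 (K2CO3, acetone), so that the cheap electrophile is limiting. This gives the phenol mono(thioacetate) F9, which differs from its neighbours by a whole phenol group and should separate easily. Unreacted F8 returns directly to the alkylation.
- TBSCl/imidazole caps the remaining phenol and gives 15.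

**Step 4.**
- **Risk:** the hindered phenoxide may attack the thioester carbonyl instead of the CH2Br carbon (acyl transfer with release of thiolate). Carbonate may also cleave the thioester during a slow alkylation.
- **Fallback:** sulfur is introduced only after the ether bonds are made. It sets out from 3 and comes back at 7.
- Ethyl bromoacetate with K2CO3 in refluxing acetone gives the bis(ethyl aryloxyacetate) F10.
- Me2AlSEt, made from AlMe3 and 5 in CH2Cl2 (0 °C → rt), exchanges both ester groups for thioesters and gives 7.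

**Further compounds**

F1 | step 6 | (S)-4-benzyl-3-(bromoacetyl)oxazolidin-2-one | O=C1OC[C@H](Cc2ccccc2)N1C(=O)CBr
F2 | step 6 | bis(N-aryloxyacetyl imide) of (−)-syringaresinol with (S)-4-benzyloxazolidin-2-one | O=C1OC[C@H](Cc2ccccc2)N1C(=O)COc1c(OC)cc(cc1OC)[C@@H]1OC[C@@H]2[C@H]1CO[C@H]2c1cc(OC)c(OCC(=O)N2[C@@H](Cc3ccccc3)COC2=O)c(OC)c1
F3 | step 6 | bis[(2S,3R)-syn aldol imide] | COc1cc(ccc1O[Si](C)(C)C(C)(C)C)[C@@H](O)[C@@H](C(=O)N1[C@@H](Cc2ccccc2)COC1=O)Oc1c(OC)cc(cc1OC)[C@@H]1OC[C@@H]2[C@H]1CO[C@H]2c1cc(OC)c(O[C@H](C(=O)N2[C@@H](Cc3ccccc3)COC2=O)[C@H](O)c2ccc(O[Si](C)(C)C(C)(C)C)c(OC)c2)c(OC)c1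
F4 | step 6 | threo,threo-tetraol (αR,βR in both arms) | COc1cc(ccc1O[Si](C)(C)C(C)(C)C)[C@@H](O)[C@@H](CO)Oc1c(OC)cc(cc1OC)[C@@H]1OC[C@@H]2[C@H]1CO[C@H]2c1cc(OC)c(O[C@H](CO)[C@H](O)c2ccc(O[Si](C)(C)C(C)(C)C)c(OC)c2)c(OC)c1
F5 | step 6 | threo,threo-diol, bis(primary TBS ether) | COc1cc(ccc1O[Si](C)(C)C(C)(C)C)[C@@H](O)[C@@H](CO[Si](C)(C)C(C)(C)C)Oc1c(OC)cc(cc1OC)[C@@H]1OC[C@@H]2[C@H]1CO[C@H]2c1cc(OC)c(O[C@H](CO[Si](C)(C)C(C)(C)C)[C@H](O)c2ccc(O[Si](C)(C)C(C)(C)C)c(OC)c2)c(OC)c1
F6 | step 6 | erythro,erythro-bis(4-nitrobenzoate) | COc1cc(ccc1O[Si](C)(C)C(C)(C)C)[C@H](OC(=O)c1ccc(cc1)[N+](=O)[O-])[C@@H](CO[Si](C)(C)C(C)(C)C)Oc1c(OC)cc(cc1OC)[C@@H]1OC[C@@H]2[C@H]1CO[C@H]2c1cc(OC)c(O[C@H](CO[Si](C)(C)C(C)(C)C)[C@@H](OC(=O)c2ccc(cc2)[N+](=O)[O-])c2ccc(O[Si](C)(C)C(C)(C)C)c(OC)c2)c(OC)c1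
F7 | step 6 | erythro,erythro-diol (αS,βR in both arms), primary and aryl TBS ethers kept | COc1cc(ccc1O[Si](C)(C)C(C)(C)C)[C@H](O)[C@@H](CO[Si](C)(C)C(C)(C)C)Oc1c(OC)cc(cc1OC)[C@@H]1OC[C@@H]2[C@H]1CO[C@H]2c1cc(OC)c(O[C@H](CO[Si](C)(C)C(C)(C)C)[C@@H](O)c2ccc(O[Si](C)(C)C(C)(C)C)c(OC)c2)c(OC)c1
F8 | step 9 | C2-symmetric bisphenol, four alkyl TBS ethers | COc1cc(ccc1O)[C@H](O[Si](C)(C)C(C)(C)C)[C@@H](CO[Si](C)(C)C(C)(C)C)Oc1c(OC)cc(cc1OC)[C@@H]1OC[C@@H]2[C@H]1CO[C@H]2c1cc(OC)c(O[C@H](CO[Si](C)(C)C(C)(C)C)[C@@H](O[Si](C)(C)C(C)(C)C)c2ccc(O)c(OC)c2)c(OC)c1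
F9 | step 9 | phenol mono(O-CH2C(O)SEt) ether, four alkyl TBS ethers | COc1cc(ccc1OCC(=O)SCC)[C@H](O[Si](C)(C)C(C)(C)C)[C@@H](CO[Si](C)(C)C(C)(C)C)Oc1c(OC)cc(cc1OC)[C@@H]1OC[C@@H]2[C@H]1CO[C@H]2c1cc(OC)c(O[C@H](CO[Si](C)(C)C(C)(C)C)[C@@H](O[Si](C)(C)C(C)(C)C)c2ccc(O)c(OC)c2)c(OC)c1
F10 | step 4 | (−)-syringaresinol 4,4'-bis(O-CH2CO2Et) ether | CCOC(=O)COc1c(OC)cc(cc1OC)[C@@H]1OC[C@@H]2[C@H]1CO[C@H]2c1cc(OC)c(OCC(=O)OCC)c(OC)c1
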